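1. Numbering: ring A = C1–C2–C3–C4(C15H3)–C5. Ring B = C1–C5=C6–C7(C11Me2OH)–C8–C9–C10(C14H3). C1' = benzylic CH on C4, and C2'–C3' begin the isobutyl group.
2. Enabling feature: the crowded C1'(H, aryl)–C4(quaternary) bond carries an ortho phenol oxygen on the aryl ring, one CH2 on each carbon (C2', C3) and two one-carbon arms on C4 (C15, C5). This is the alkene of a coumarin-3-carboxylate after syn addition of isoprene.
3. Cuts, in retrosynthetic order: three O–Me and two aryl–CHO bonds; C5=C6 (ring B, carbonyl coupling); C1=C2 (ring A, intramolecular olefination) and C1–C5 (phosphonate addition); C2 and C3' rejoined to a helper cyclohexene; C1'–C2' and C3–C4 (Diels–Alder).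
4. Forward order: pyranone ring, helper cyclohexene, lactone carbonyl reduced to C15H3, carvone-derived chain (C1, C6–C14) joined at C5, helper ring cut, ring A, ring B, arene formylated and demethylated.
5. Stereochemistry: C1'/C4 come from the cycloaddition (relative: suprafacial addition to a ring-locked alkene; absolute: chiral copper chelate). C7 comes from (R)-carvone. C10 and C1 are set by equilibration next to a ketone.

Key step: step 2

Assumption: the sense of induction in step 2 is inferred from the distorted square-planar chelate model. The ligand is written as (S,S)-t-Bu-box, 2,2'-(propane-2,2-diyl)bis[(4S)-4-tert-butyl-4,5-dihydro-1,3-oxazole]; its commercial mirror image is used if the first run shows the opposite sense.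
Abbreviation: TBS = tert-butyldimethylsilyl. Stereodescriptors with primed or guaiane locants refer to the numbering in line 1.

Step 1
Reactants: 1 2-hydroxy-4,6-dimethoxybenzaldehyde; 2 tert-butyl methyl malonate
Product: 4 tert-butyl 5,7-dimethoxy-2-oxo-2H-chromene-3-carboxylate, via (E)-benzylidenemalonate 3 (not isolated)
Conditions: piperidine (cat.), AcOH (cat.), toluene, reflux, Dean–Stark
Reagents that add atoms: none
Why: Knoevenagel condensation followed by lactonisation, in which the reversible condensation funnels through the E isomer 3, whose phenol attacks the unhindered methyl ester and not the tert-butyl ester, so methanol is lost and the bulky ester stays next to the lactone carbonyl.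

Step 2
Reactants: 4 tert-butyl 5,7-dimethoxy-2-oxo-2H-chromene-3-carboxylate; 5 isoprene
Product: 6 tert-butyl (6aS,10aS)-1,3-dimethoxy-9-methyl-6-oxo-6a,7,10,10a-tetrahydro-6H-benzo[c]chromene-6a-carboxylate (cis-fused)
Conditions: [Cu((S,S)-t-Bu-box)](SbF6)2 (15 mol %), isoprene (10 equiv), CH2Cl2, 25 °C, sealed tube
Reagents that add atoms: none
Why: Proposed new method: thermal, high-pressure and Lewis acid promoted Diels–Alder additions of 2-substituted butadienes to 3-alkoxycarbonylcoumarins are known, and divalent copper bis(oxazoline) chelates are established for alkylidene malonates and acryloyl imides, but the enantioselective combination on a coumarin ester has not been shown. The lactone and ester carbonyl groups bind the copper dication as a six-membered chelate that lowers the LUMO of the pyranone alkene, and isoprene adds in a concerted, asynchronous, normal-demand [4+2] cycloaddition. The helper cyclohexene closes by suprafacial bonding at both alkene carbons (C1'–C2' and C3–C4 form together), so H-C1' and the ester end cis while aryl and lactone carbonyl stay cis because the pyranone ring ties them, which fixes C1' relative to C4 and makes the lactone carbon the future C15 and the ester carbon the future C5. The absolute configuration is set by the tert-butyl groups of the ligand, which should leave open only the face that is Re at the ester-bearing carbon and Si at the benzylic carbon. Regiochemistry follows the para rule: the isoprene CH2 next to the methyl-bearing carbon has the larger HOMO coefficient and bonds to the benzylic β-carbon, which holds the larger LUMO coefficient of the doubly activated alkene, so the ring methyl ends next to C2'. Endo/exo selectivity is not needed because both diene termini are unsubstituted.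

Step 3
Reactants: 6 cis-fused lactone ester
Product: 7 tert-butyl (1R,6S)-1-(hydroxymethyl)-6-(2-hydroxy-4,6-dimethoxyphenyl)-4-methylcyclohex-3-ene-1-carboxylate
Conditions: LiBH4, THF, 0 °C to rt
Reagents that add atoms: none
Why: Chemoselective hydride reduction, because the aryl lactone is a far better acyl donor than the neopentyl tert-butyl ester, so only the carbonyl cis to the aryl group is opened and reduced and the two arms on C4 stay different.

Step 4
Reactants: 7 phenol alcohol
Product: 8 tert-butyl (1R,6S)-1-(hydroxymethyl)-4-methyl-6-(2,4,6-trimethoxyphenyl)cyclohex-3-ene-1-carboxylate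
Conditions: MeI, K2CO3, acetone, reflux
Reagents that add atoms: iodomethane, CI
Why: Williamson ether synthesis in which carbonate deprotonates only the phenol, so the primary alcohol stays free.

Step 5
Reactants: 8 hydroxymethyl ester
Product: 9 tert-butyl (1R,6S)-1-{[(imidazol-1-ylcarbonothioyl)oxy]methyl}-4-methyl-6-(2,4,6-trimethoxyphenyl)cyclohex-3-ene-1-carboxylate
Conditions: (imidazol-1-yl)2C=S, DMAP (cat.), toluene, 90 °C
Reagents that add atoms: 1,1'-thiocarbonyldiimidazole, S=C(n1ccnc1)n1ccnc1
Why: Thioacylation of the alcohol as the first half of a Barton–McCombie deoxygenation, run without strong base so that the β-hydroxy ester cannot lose formaldehyde by retro-aldol cleavage.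

Step 6
Reactants: 9 imidazolyl thionocarbonate
Product: 10 tert-butyl (1R,6S)-1,4-dimethyl-6-(2,4,6-trimethoxyphenyl)cyclohex-3-ene-1-carboxylate
Conditions: Bu3SnH, AIBN (cat.), toluene, reflux
Reagents that add atoms: none
Why: Barton–McCombie radical deoxygenation, which turns the former lactone carbon into C15H3 without a substitution at the neopentyl carbon, where an ortho methoxy group could otherwise take part.

Step 7
Reactants: 10 tert-butyl ester
Product: 11 [(1R,6R)-1,4-dimethyl-6-(2,4,6-trimethoxyphenyl)cyclohex-3-en-1-yl]methanol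
Conditions: LiAlH4, THF, reflux
Reagents that add atoms: none
Why: Ester reduction with LiAlH4, which is strong enough for a hindered tert-butyl ester and leaves the alkene and the aryl ethers untouched.

Step 8
Reactants: 11 neopentyl alcohol
Product: 12 (1R,6S)-1,4-dimethyl-6-(2,4,6-trimethoxyphenyl)cyclohex-3-ene-1-carbaldehyde
Conditions: Dess–Martin periodinane, CH2Cl2, rt
Reagents that add atoms: none
Why: Dess–Martin oxidation to the C5 aldehyde, which has no α-hydrogen and therefore cannot epimerise or enolise.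

Step 9
Reactants: 13 (R)-(-)-carvone
Product: 14 (5R)-5-(2-hydroxypropan-2-yl)-2-methylcyclohex-2-en-1-one
Conditions: 50% aq. H2SO4, 0 °C
Reagents that add atoms: water, O
Why: Acid-catalysed Markovnikov hydration of the isopropenyl group, while the protonated enone alkene is deactivated and the stereocentre (future C7) is not involved.

Step 10
Reactants: 14 hydroxy enone
Product: 16 (2R,5R)-5-(2-hydroxypropan-2-yl)-2-methylcyclohexan-1-one, via cis-ketone 15 (not isolated)
Conditions: H2 (1 atm), Pd/C, EtOAc, rt; filter; NaOMe (cat.), MeOH, rt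
Reagents that add atoms: none
Why: Heterogeneous hydrogenation saturates the only C=C bond and methoxide then equilibrates the α-carbon, so the new stereocentre (future C10) is set under thermodynamic control as the diequatorial trans isomer and residual cis epimer is removed by chromatography.

Step 11
Reactants: 16 trans hydroxy ketone
Product: 17 (2R,5R)-5-[2-(TBSO)propan-2-yl]-2-methylcyclohexan-1-one
Conditions: TBSOTf, 2,6-lutidine, CH2Cl2, 0 °C
Reagents that add atoms: tert-butyldimethylsilyl triflate, CC(C)(C)[Si](C)(C)OS(=O)(=O)C(F)(F)F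
Why: Silylation of a tertiary alcohol with a silyl triflate, which blocks the later β-hydroxy aldehyde from retro-aldol cleavage.

Step 12
Reactants: 17 silyl ether ketone
Product: 19 (2R,5R,6S)-6-hydroxy-5-[2-(TBSO)propan-2-yl]-2-methylcyclohexan-1-one, via potassium enolate 18 (not isolated)
Conditions: KHMDS, THF, -78 °C; 2-(phenylsulfonyl)-3-phenyloxaziridine, -78 °C
Reagents that add atoms: 2-(phenylsulfonyl)-3-phenyloxaziridine, O=S(=O)(N1OC1c1ccccc1)c1ccccc1
Why: Kinetic enolisation at the CH2 side followed by Davis enolate hydroxylation, in which oxygen should enter trans to the neighbouring side chain, although either carbinol epimer serves because this centre is destroyed in step 13.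

Step 13
Reactants: 19 α-ketol
Product: 20 methyl (2R,5S)-6-(TBSO)-5-formyl-2,6-dimethylheptanoate
Conditions: Pb(OAc)4, MeOH/toluene, 0 °C
Reagents that add atoms: methanol, CO
Why: Criegee-type cleavage of the α-ketol through its methyl hemiketal, which cuts the bond between the old carbonyl carbon (future C1) and the carbinol carbon (future C6) and delivers the two ends at different oxidation levels.

Step 14
Reactants: 20 aldehyde ester
Product: 21 methyl (2R,5S)-6-(TBSO)-5-(dimethoxymethyl)-2,6-dimethylheptanoate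
Conditions: HC(OMe)3, PPTS (cat.), MeOH, rt
Reagents that add atoms: trimethyl orthoformate, COC(OC)OC
Why: Mild acid-catalysed acetalisation, which masks C6 and protects the adjacent C7 stereocentre from enolisation for the following steps.

Step 15
Reactants: 21 acetal ester
Product: 22 (2R,5S)-6-(TBSO)-5-(dimethoxymethyl)-2,6-dimethylheptan-1-ol
Conditions: LiAlH4, Et2O, 0 °C
Reagents that add atoms: none
Why: Ester reduction with LiAlH4, which is fast at low temperature and so leaves the α-methyl stereocentre intact.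

Step 16
Reactants: 22 primary alcohol
Product: 23 (2R,5S)-6-(TBSO)-1-iodo-5-(dimethoxymethyl)-2,6-dimethylheptane
Conditions: I2, PPh3, imidazole, CH2Cl2, 0 °C to rt
Reagents that add atoms: iodine, II
Why: Appel-type iodination of a primary alcohol under buffered conditions that the acetal and the silyl ether tolerate.

Step 17
Reactants: 23 primary iodide
Product: 24 diethyl [(2R,5S)-6-(TBSO)-5-(dimethoxymethyl)-2,6-dimethylheptyl]phosphonate
Conditions: P(OEt)3, neat, 150 °C
Reagents that add atoms: triethyl phosphite, CCOP(OCC)OCC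
Why: Michaelis–Arbuzov reaction of a primary iodide, which turns C1 into the nucleophilic carbon needed for both of its new bonds.

Step 18
Reactants: 24 chain phosphonate; 12 C5 aldehyde
Product: 26 diethyl {(3R,6S)-7-(TBSO)-6-(dimethoxymethyl)-1-[(1R,6R)-1,4-dimethyl-6-(2,4,6-trimethoxyphenyl)cyclohex-3-en-1-yl]-1-hydroxy-3,7-dimethyloctan-2-yl}phosphonate (epimers at C1 and C5), via lithiated phosphonate 25 (not isolated)
Conditions: n-BuLi, THF, -78 °C; then 12, -78 to 0 °C
Reagents that add atoms: none
Why: Addition of an α-lithiated alkylphosphonate to a non-enolisable aldehyde forms C1–C5, the lithium β-alkoxy phosphonate does not eliminate, and the two new centres need no control because C5 is oxidised in step 19 and C1 becomes sp2 in step 21.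

Step 19
Reactants: 26 β-hydroxy phosphonate
Product: 27 the corresponding β-keto phosphonate (C5=O; 1'S,4R,7S,10R; epimers at C1)
Conditions: Dess–Martin periodinane, NaHCO3, CH2Cl2, rt
Reagents that add atoms: none
Why: Buffered Dess–Martin oxidation of a β-hydroxy phosphonate, a standard entry to β-keto phosphonates when the matching ester is too hindered for direct acylation.

Step 20
Reactants: 27 β-keto phosphonate
Product: 28 ring-opened keto aldehyde (C3' methyl ketone and C2 aldehyde; 1'S,4R,7S,10R; epimers at C1)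
Conditions: OsO4 (cat.), NaIO4, 2,6-lutidine, dioxane/H2O, rt
Reagents that add atoms: osmium tetroxide (oxygen carrier), O=[Os](=O)(=O)=O; sodium periodate (terminal oxygen source), [Na+].[O-]I(=O)(=O)=O
Why: Lemieux–Johnson cleavage of the only alkene cuts the helper ring into the C3' methyl ketone and the C2 aldehyde, and it is preferred to ozone because the trimethoxyarene is sensitive to ozone.

Step 21
Reactants: 28 keto aldehyde phosphonate
Product: 29 (5R)-2-[(2R,5S)-6-(TBSO)-5-(dimethoxymethyl)-6-methylheptan-2-yl]-5-methyl-5-[(1S)-3-oxo-1-(2,4,6-trimethoxyphenyl)butyl]cyclopent-2-en-1-one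
Conditions: K2CO3, 18-crown-6, toluene, 60 °C
Reagents that add atoms: none
Why: Intramolecular Horner–Wadsworth–Emmons olefination, in which the acidic β-keto phosphonate is the only carbon acid ionised by carbonate and the aldehyde (five-membered ring) reacts faster than the methyl ketone (six-membered ring), so ring A closes at C1=C2.

Step 22
Reactants: 29 cyclopentenone methyl ketone
Product: 30 (5R)-2-[(2R,5S)-6-(TBSO)-5-(dimethoxymethyl)-6-methylheptan-2-yl]-5-methyl-5-[(1S)-3-methyl-1-(2,4,6-trimethoxyphenyl)but-3-en-1-yl]cyclopent-2-en-1-one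
Conditions: MePPh3Br, KOt-Bu, THF, 0 °C
Reagents that add atoms: methyltriphenylphosphonium bromide, C[P+](c1ccccc1)(c1ccccc1)c1ccccc1.[Br-]
Why: Wittig methylenation, selective for the open methyl ketone because the ring carbonyl is shielded by the quaternary C4 and the branched substituent on C1.

Step 23
Reactants: 30 dienone
Product: 32 (2R,5R)-2-[(2R,5S)-6-(TBSO)-5-(dimethoxymethyl)-6-methylheptan-2-yl]-5-methyl-5-[(1S)-3-methyl-1-(2,4,6-trimethoxyphenyl)butyl]cyclopentan-1-one, via C1-epimeric ketone 31 (not isolated)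
Conditions: H2 (4 atm), Pd/C, EtOAc, rt; filter; NaOMe (cat.), MeOH, rt
Reagents that add atoms: none
Why: Heterogeneous hydrogenation saturates the isobutenyl group and the enone alkene from the face of the small C15 methyl group, which first places the chain cis to the large C4 substituent (31), and methoxide-catalysed epimerisation next to the C5 ketone then moves it to the pseudo-equatorial position anti to that substituent, so C1 is set under thermodynamic control and leftover 31 can be re-equilibrated.

Step 24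
Reactants: 32 acetal ketone
Product: 33 (2R,5R)-2-[(2R,5S)-6-(TBSO)-5-formyl-6-methylheptan-2-yl]-5-methyl-5-[(1S)-3-methyl-1-(2,4,6-trimethoxyphenyl)butyl]cyclopentan-1-one
Conditions: PPTS (cat.), acetone/H2O, 50 °C
Reagents that add atoms: water, O
Why: Mild acid hydrolysis of a dimethyl acetal, which frees the C6 aldehyde only one step before it is consumed and is too weak to cleave the tertiary TBS ether.

Step 25
Reactants: 33 keto aldehyde
Product: 34 (1R,3aR,4R,7R)-7-[2-(TBSO)propan-2-yl]-1,4-dimethyl-1-[(1R)-3-methyl-1-(2,4,6-trimethoxyphenyl)butyl]-1,2,3,3a,4,5,6,7-octahydroazulene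
Conditions: TiCl3(DME)1.5, Zn–Cu, DME, reflux, slow addition of 33
Reagents that add atoms: none
Why: Intramolecular McMurry coupling, in which low-valent titanium joins the C5 ketone and the C6 aldehyde to a titanium pinacolate and deoxygenates it at reflux, so the alkene is placed unambiguously at C5=C6, the seven-membered ring B closes under high dilution and no new stereocentre is formed.

Step 26
Reactants: 34 hydroazulene trimethyl ether
Product: 36 3-{(1R)-1-[(1R,3aR,4R,7R)-7-[2-(TBSO)propan-2-yl]-1,4-dimethyl-1,2,3,3a,4,5,6,7-octahydroazulen-1-yl]-3-methylbutyl}-2,4,6-trimethoxybenzaldehyde, via aryllithium 35 (not isolated)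
Conditions: n-BuLi, TMEDA, THF, 0 °C; DMF; H2O
Reagents that add atoms: N,N-dimethylformamide, CN(C)C=O
Why: Directed ortho-metalation, because a ring C–H flanked by two methoxy groups is by far the most acidic site, the two such positions are equivalent by rotation about the C1'–aryl bond, and DMF formylates the aryllithium without touching the alkene or the silyl ether.

Step 27
Reactants: 36 monoaldehyde
Product: 39 5-{(1R)-1-[(1R,3aR,4R,7R)-7-[2-(TBSO)propan-2-yl]-1,4-dimethyl-1,2,3,3a,4,5,6,7-octahydroazulen-1-yl]-3-methylbutyl}-2,4,6-trimethoxybenzene-1,3-dicarbaldehyde, via lithium amino alkoxide 37 (not isolated), via ring-lithiated amino alkoxide 38 (not isolated)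
Conditions: MeNHCH2CH2NMe2, n-BuLi, THF, -20 °C; 36; n-BuLi, 0 °C; DMF; H2O
Reagents that add atoms: N,N-dimethylformamide, CN(C)C=O
Why: The aldehyde is masked in the flask as a lithium α-amino alkoxide that withstands n-BuLi, so a second directed ortho-metalation at the last ring C–H between two methoxy groups and a DMF quench give the dialdehyde after hydrolysis.

Step 28
Reactants: 39 silyl ether dialdehyde
Product: 40 5-{(1R)-1-[(1R,3aR,4R,7R)-7-(2-hydroxypropan-2-yl)-1,4-dimethyl-1,2,3,3a,4,5,6,7-octahydroazulen-1-yl]-3-methylbutyl}-2,4,6-trimethoxybenzene-1,3-dicarbaldehyde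
Conditions: HF·pyridine, THF, 0 °C to rt
Reagents that add atoms: none
Why: Fluoride-driven desilylation, buffered by pyridine so that the tertiary alcohol does not ionise and the trisubstituted alkene does not migrate.

Step 29
Reactants: 40 macrocarpal D trimethyl ether
Product: 41 (-)-macrocarpal D
Conditions: p-TolSH, n-BuLi, HMPA/toluene, reflux; aq. HCl
Reagents that add atoms: none
Why: SN2 demethylation by a soft thiolate, which works because every methoxy group is ortho or para to a formyl group and so gives a stabilised phenoxide, while the non-acidic medium spares the tertiary alcohol and the alkene that boron halides would ionise.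

Compound list
1 | 2-hydroxy-4,6-dimethoxybenzaldehyde | COc1cc(O)c(C=O)c(OC)c1 | starting material
2 | tert-butyl methyl malonate | COC(=O)CC(=O)OC(C)(C)C | starting material
3 | 1-tert-butyl 3-methyl (E)-2-(2-hydroxy-4,6-dimethoxybenzylidene)malonate | COC(=O)/C(C(=O)OC(C)(C)C)=C\c1c(O)cc(OC)cc1OC | intermediate
4 | tert-butyl 5,7-dimethoxy-2-oxo-2H-chromene-3-carboxylate | CC(C)(C)OC(=O)C1=Cc2c(OC)cc(OC)cc2OC1=O | intermediate
5 | isoprene | C=CC(C)=C | starting material
6 | tert-butyl (6aS,10aS)-1,3-dimethoxy-9-methyl-6-oxo-6a,7,10,10a-tetrahydro-6H-benzo[c]chromene-6a-carboxylate | C1[C@@H](c2c(OC)cc(OC)cc2O3)[C@@](C(=O)OC(C)(C)C)(C3=O)CC=C1C | intermediate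
7 | tert-butyl (1R,6S)-1-(hydroxymethyl)-6-(2-hydroxy-4,6-dimethoxyphenyl)-4-methylcyclohex-3-ene-1-carboxylate | C1[C@@H](c2c(OC)cc(OC)cc2O)[C@@](C(=O)OC(C)(C)C)(CO)CC=C1C | intermediate
8 | tert-butyl (1R,6S)-1-(hydroxymethyl)-4-methyl-6-(2,4,6-trimethoxyphenyl)cyclohex-3-ene-1-carboxylate | C1[C@@H](c2c(OC)cc(OC)cc2OC)[C@@](C(=O)OC(C)(C)C)(CO)CC=C1C | intermediate
9 | tert-butyl (1R,6S)-1-{[(imidazol-1-ylcarbonothioyl)oxy]methyl}-4-methyl-6-(2,4,6-trimethoxyphenyl)cyclohex-3-ene-1-carboxylate | C1[C@@H](c2c(OC)cc(OC)cc2OC)[C@@](C(=O)OC(C)(C)C)(COC(=S)n2ccnc2)CC=C1C | intermediate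
10 | tert-butyl (1R,6S)-1,4-dimethyl-6-(2,4,6-trimethoxyphenyl)cyclohex-3-ene-1-carboxylate | C1[C@@H](c2c(OC)cc(OC)cc2OC)[C@@](C(=O)OC(C)(C)C)(C)CC=C1C | intermediate
11 | [(1R,6R)-1,4-dimethyl-6-(2,4,6-trimethoxyphenyl)cyclohex-3-en-1-yl]methanol | C1[C@@H](c2c(OC)cc(OC)cc2OC)[C@@](CO)(C)CC=C1C | intermediate
12 | (1R,6S)-1,4-dimethyl-6-(2,4,6-trimethoxyphenyl)cyclohex-3-ene-1-carbaldehyde | C1[C@@H](c2c(OC)cc(OC)cc2OC)[C@@](C=O)(C)CC=C1C | intermediate
13 | (R)-(-)-carvone | CC1=CC[C@H](CC1=O)C(C)=C | starting material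
14 | (5R)-5-(2-hydroxypropan-2-yl)-2-methylcyclohex-2-en-1-one | CC1=CC[C@H](CC1=O)C(C)(C)O | intermediate
15 | (2S,5R)-5-(2-hydroxypropan-2-yl)-2-methylcyclohexan-1-one (cis) | O=C1C[C@H](C(C)(C)O)CC[C@@H]1C | intermediate
16 | (2R,5R)-5-(2-hydroxypropan-2-yl)-2-methylcyclohexan-1-one (trans) | O=C1C[C@H](C(C)(C)O)CC[C@H]1C | intermediate
17 | (2R,5R)-5-[2-(TBSO)propan-2-yl]-2-methylcyclohexan-1-one | O=C1C[C@H](C(C)(C)O[Si](C)(C)C(C)(C)C)CC[C@H]1C | intermediate
18 | potassium enolate of 17 on the CH2 side | [K+].[O-]C1=C[C@H](C(C)(C)O[Si](C)(C)C(C)(C)C)CC[C@H]1C | intermediate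
19 | (2R,5R,6S)-6-hydroxy-5-[2-(TBSO)propan-2-yl]-2-methylcyclohexan-1-one | O=C1[C@@H](O)[C@H](C(C)(C)O[Si](C)(C)C(C)(C)C)CC[C@H]1C | intermediate
20 | methyl (2R,5S)-6-(TBSO)-5-formyl-2,6-dimethylheptanoate | COC(=O)[C@H](C)CC[C@@H](C(C)(C)O[Si](C)(C)C(C)(C)C)C=O | intermediate
21 | methyl (2R,5S)-6-(TBSO)-5-(dimethoxymethyl)-2,6-dimethylheptanoate | COC(=O)[C@H](C)CC[C@@H](C(C)(C)O[Si](C)(C)C(C)(C)C)C(OC)OC | intermediate
22 | (2R,5S)-6-(TBSO)-5-(dimethoxymethyl)-2,6-dimethylheptan-1-ol | OC[C@H](C)CC[C@@H](C(C)(C)O[Si](C)(C)C(C)(C)C)C(OC)OC | intermediate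
23 | (2R,5S)-6-(TBSO)-1-iodo-5-(dimethoxymethyl)-2,6-dimethylheptane | IC[C@H](C)CC[C@@H](C(C)(C)O[Si](C)(C)C(C)(C)C)C(OC)OC | intermediate
24 | diethyl [(2R,5S)-6-(TBSO)-5-(dimethoxymethyl)-2,6-dimethylheptyl]phosphonate | CCOP(=O)(OCC)C[C@H](C)CC[C@@H](C(C)(C)O[Si](C)(C)C(C)(C)C)C(OC)OC | intermediate
25 | α-lithio derivative of 24 | CCOP(=O)(OCC)C([Li])[C@H](C)CC[C@@H](C(C)(C)O[Si](C)(C)C(C)(C)C)C(OC)OC | intermediate
26 | β-hydroxy phosphonate (1'R,4R,7S,10R; epimers at C1 and C5) | C1[C@@H](c2c(OC)cc(OC)cc2OC)[C@@](C(O)C(P(=O)(OCC)OCC)[C@H](C)CC[C@@H](C(C)(C)O[Si](C)(C)C(C)(C)C)C(OC)OC)(C)CC=C1C | intermediate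
27 | β-keto phosphonate (1'S,4R,7S,10R; epimers at C1) | C1[C@@H](c2c(OC)cc(OC)cc2OC)[C@@](C(=O)C(P(=O)(OCC)OCC)[C@H](C)CC[C@@H](C(C)(C)O[Si](C)(C)C(C)(C)C)C(OC)OC)(C)CC=C1C | intermediate
28 | ring-opened keto aldehyde phosphonate (1'S,4R,7S,10R; epimers at C1) | CC(=O)C[C@@H](c1c(OC)cc(OC)cc1OC)[C@@](C(=O)C(P(=O)(OCC)OCC)[C@H](C)CC[C@@H](C(C)(C)O[Si](C)(C)C(C)(C)C)C(OC)OC)(C)CC=O | intermediate
29 | ring A cyclopentenone with C3' methyl ketone (1'S,4R,7S,10R) | CC(=O)C[C@@H](c1c(OC)cc(OC)cc1OC)[C@@]1(C)CC=C(C1=O)[C@H](C)CC[C@@H](C(C)(C)O[Si](C)(C)C(C)(C)C)C(OC)OC | intermediate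
30 | ring A cyclopentenone with isobutenyl group (1'S,4R,7S,10R) | CC(=C)C[C@@H](c1c(OC)cc(OC)cc1OC)[C@@]1(C)CC=C(C1=O)[C@H](C)CC[C@@H](C(C)(C)O[Si](C)(C)C(C)(C)C)C(OC)OC | intermediate
31 | cyclopentanone, C1 epimer (1S,1'S,4R,7S,10R) | CC(C)C[C@@H](c1c(OC)cc(OC)cc1OC)[C@@]1(C)CC[C@H](C1=O)[C@H](C)CC[C@@H](C(C)(C)O[Si](C)(C)C(C)(C)C)C(OC)OC | intermediate
32 | cyclopentanone acetal (1R,1'S,4R,7S,10R) | CC(C)C[C@@H](c1c(OC)cc(OC)cc1OC)[C@@]1(C)CC[C@@H](C1=O)[C@H](C)CC[C@@H](C(C)(C)O[Si](C)(C)C(C)(C)C)C(OC)OC | intermediate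
33 | cyclopentanone aldehyde (1R,1'S,4R,7S,10R) | CC(C)C[C@@H](c1c(OC)cc(OC)cc1OC)[C@@]1(C)CC[C@@H](C1=O)[C@H](C)CC[C@@H](C(C)(C)O[Si](C)(C)C(C)(C)C)C=O | intermediate
34 | hydroazulene TBS ether with 2,4,6-trimethoxyphenyl group (1R,1'R,4R,7R,10R) | CC(C)C[C@@H](c1c(OC)cc(OC)cc1OC)[C@@]1(C)CC[C@H]2C1=C[C@H](C(C)(C)O[Si](C)(C)C(C)(C)C)CC[C@H]2C | intermediate
35 | 3-lithio derivative of 34 | CC(C)C[C@@H](c1c(OC)c([Li])c(OC)cc1OC)[C@@]1(C)CC[C@H]2C1=C[C@H](C(C)(C)O[Si](C)(C)C(C)(C)C)CC[C@H]2C | intermediate
36 | monoaldehyde TBS ether | CC(C)C[C@@H](c1c(OC)c(C=O)c(OC)cc1OC)[C@@]1(C)CC[C@H]2C1=C[C@H](C(C)(C)O[Si](C)(C)C(C)(C)C)CC[C@H]2C | intermediate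
37 | lithium α-amino alkoxide of 36 | CC(C)C[C@@H](c1c(OC)c(C(O[Li])N(C)CCN(C)C)c(OC)cc1OC)[C@@]1(C)CC[C@H]2C1=C[C@H](C(C)(C)O[Si](C)(C)C(C)(C)C)CC[C@H]2C | intermediate
38 | ring-lithiated α-amino alkoxide | CC(C)C[C@@H](c1c(OC)c(C(O[Li])N(C)CCN(C)C)c(OC)c([Li])c1OC)[C@@]1(C)CC[C@H]2C1=C[C@H](C(C)(C)O[Si](C)(C)C(C)(C)C)CC[C@H]2C | intermediate
39 | dialdehyde TBS ether trimethyl ether | CC(C)C[C@@H](c1c(OC)c(C=O)c(OC)c(C=O)c1OC)[C@@]1(C)CC[C@H]2C1=C[C@H](C(C)(C)O[Si](C)(C)C(C)(C)C)CC[C@H]2C | intermediate
40 | macrocarpal D trimethyl ether | CC(C)C[C@@H](c1c(OC)c(C=O)c(OC)c(C=O)c1OC)[C@@]1(C)CC[C@H]2C1=C[C@H](C(C)(C)O)CC[C@H]2C | intermediate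
41 | (-)-macrocarpal D, 5-{(1R)-1-[(1R,3aR,4R,7R)-7-(2-hydroxypropan-2-yl)-1,4-dimethyl-1,2,3,3a,4,5,6,7-octahydroazulen-1-yl]-3-methylbutyl}-2,4,6-trihydroxybenzene-1,3-dicarbaldehyde | CC(C)C[C@@H](c1c(O)c(C=O)c(O)c(C=O)c1O)[C@@]1(C)CC[C@H]2C1=C[C@H](C(C)(C)O)CC[C@H]2C | target

Total step count: 29. Longest linear sequence: 21 steps, from (R)-carvone 13 through steps 9–17 and then steps 18–29. The arene branch (steps 1–8, then 18–29) has 20 steps.

Steps most likely to fail

Step 2 (new method).
- Turnover may be slow, because two methoxy groups feed electron density into the alkene and the peri methoxy group crowds the benzylic carbon.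
- The cationic copper complex may oligomerise isoprene or strip the tert-butyl ester.
- A diene without terminal substituents may be poorly discriminated between the two faces.
- Fallback: it sets out from 4 and 5 and uses only known chemistry. The uncatalysed Diels–Alder reaction (toluene, 160 °C, sealed tube, radical inhibitor, or high pressure in CH2Cl2) is established for 3-alkoxycarbonylcoumarins with 2-substituted butadienes. It gives the racemic cis-fused adduct F1 with the same regiochemistry. Preparative chromatography on a chiral stationary phase then delivers 6, where the route is rejoined.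

Step 25.
- The hindered C5 ketone may stop at the pinacol stage, or intermolecular aldehyde coupling may outrun it.
- The long reflux with Lewis acidic titanium may epimerise C7 next to the aldehyde or expel the β-silyloxy group.
- Fallback: it sets out from 33 and replaces carbonyl coupling by olefin metathesis. Ph3P=CH2 at low temperature methylenates only the aldehyde and gives the vinyl ketone F2. Cp2TiMe2 in toluene at 80 °C, a non-basic reagent that tolerates crowded enolisable ketones, converts the C5 ketone into the exocyclic methylene diene F3. Ring-closing metathesis with the second-generation Hoveyda–Grubbs catalyst in hot toluene then closes ring B at C5=C6 and returns to 34.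

Step 23.
- The equilibrium at C1 may not lie far enough on the side of the anti isomer.
- Palladium may move the ring alkene toward C10 before reduction and erode that centre.
- Fallback: it sets out from 30 and replaces thermodynamic control by hydroxyl-directed delivery of hydrogen. Luche reduction (NaBH4, CeCl3·7H2O, MeOH) brings hydride to C5 from the face of the C15 methyl group and gives the allylic alcohol F4, with the hydroxyl group on the face of the large C4 substituent. Hydrogenation with [Ir(cod)(PCy3)(py)]PF6 in CH2Cl2 adds hydrogen to C1=C2 syn to that hydroxyl group and also saturates the isobutenyl group, which gives the cyclopentanol F5 with H-C1 on the required face. Dess–Martin oxidation then returns to 32.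

Further compounds
F1 | step 2 | racemic cis-fused adduct (6 and its mirror image, 1:1) | C1[C@@H](c2c(OC)cc(OC)cc2O3)[C@@](C(=O)OC(C)(C)C)(C3=O)CC=C1C.C1[C@H](c2c(OC)cc(OC)cc2O3)[C@](C(=O)OC(C)(C)C)(C3=O)CC=C1C
F2 | step 25 | vinyl ketone (1R,1'S,4R,7R,10R): 33 with CH=CH2 in place of CHO | CC(C)C[C@@H](c1c(OC)cc(OC)cc1OC)[C@@]1(C)CC[C@@H](C1=O)[C@H](C)CC[C@@H](C(C)(C)O[Si](C)(C)C(C)(C)C)C=C
F3 | step 25 | diene (1R,1'R,4R,7R,10R): F2 with C5=CH2 in place of C5=O | CC(C)C[C@@H](c1c(OC)cc(OC)cc1OC)[C@@]1(C)CC[C@@H](C1=C)[C@H](C)CC[C@@H](C(C)(C)O[Si](C)(C)C(C)(C)C)C=C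
F4 | step 23 | allylic alcohol (1'R,4R,5S,7S,10R): 30 with C5-OH cis to the C1' substituent | CC(=C)C[C@@H](c1c(OC)cc(OC)cc1OC)[C@@]1(C)CC=C([C@H]1O)[C@H](C)CC[C@@H](C(C)(C)O[Si](C)(C)C(C)(C)C)C(OC)OC
F5 | step 23 | cyclopentanol (1R,1'R,4R,5R,7S,10R): H-C1 and C5-OH cis | CC(C)C[C@@H](c1c(OC)cc(OC)cc1OC)[C@@]1(C)CC[C@@H]([C@H]1O)[C@H](C)CC[C@@H](C(C)(C)O[Si](C)(C)C(C)(C)C)C(OC)OC
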